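## Analysis of the target

Atom labels used throughout: ring A is the cyclopentane C1–C5; ring B is the cyclopent-2-enone C1'–C5' (C1' bonded to C5, C2' the ketone, C3'=C4', C5' bearing the methyl group); the side chain on C3 is Cα(CH3)=Cβ–Cγ=Cδ–Cε(CH3)2OOH.

The target 22 is two five-membered carbocycles joined by the single bond C5–C1'. Ring A carries a tertiary hydroxyl and an acetoxymethyl group on the fully substituted C1, and on C3 an (E,E)-diene that ends in a tertiary allylic hydroperoxide. There are five stereocentres: C1 (R), C3 (S), C5 (S), C1' (S) and C5' (R). The three carbon substituents of ring A (CH2OAc, side chain, ring B) sit on one face and the C1 hydroxyl on the other; on ring B the C1' substituent and the C5' methyl are cis. The sensitive groups are the hydroperoxide (destroyed by hydrides, organometallics, phosphines and low-valent metals), the conjugated diene, the enone, and C1', which is enolisable and holds the less comfortable cis arrangement. The hard part is the contiguous array C1/C5/C1'/C5' across a ring–ring bond, with a remote C3 centre and a peroxide that has to come last. The plan rests on one feature: C1 and C3 each carry exactly one exocyclic carbon (the CH2OAc carbon and Cα), 1,3 to each other across the C2 methylene. That is the pattern of a cyclopent-1-ene-1,4-dicarboxylate, whose C1=C5 alkene can later supply both the C1–O bond and the C5–C1' bond.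

## Retrosynthetic reasoning

**Cε–O bond (22 ⇒ 21).** The hydroperoxide is removed first, because it survives none of the earlier reagents. Cutting Cε–O and moving the alkene from Cγ=Cδ to Cδ=Cε gives the skipped diene 21. The forward step is a Schenck ene reaction that must pick the terminal alkene and take a hydrogen from the doubly allylic Cγ.

**Acetate (21 ⇒ 20).** The acyl–oxygen bond is cut to diol 20. Forward, only the primary hydroxyl should react; the tertiary one is hindered.

**C3'=C4' (20 ⇒ 19).** Ring B is opened at its alkene rather than at a C–C single bond, because a ring-closing metathesis fixes the alkene position and touches neither C1' nor C5'. This gives the acyclic vinyl ketone 19 with both ring-B stereocentres in place.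

**C2'–C3' (19 ⇒ 18 ⇒ 17).** The vinyl group is removed from the ketone carbon. C2' then becomes a carboxyl carbon, stored as the Weinreb amide 18 and before that as the carbonyl of δ-lactone 17, in which the C1 hydroxymethyl oxygen is the ring oxygen.

**C5–C1' (17 ⇒ 15, through 16).** This is the ring–ring bond. It is cut so that C1' is an ester enolate carbon tethered to the C1 hydroxymethyl group and C5 is an epoxide carbon. Forward, attack with inversion at C5 sets C5, releases the C1 oxygen as the tertiary alcohol on the face opposite to ring B, and places C1' in a cis-fused lactone where its configuration can be controlled.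

**Ester C–O (15 ⇒ 12 + 14; 14 ⇐ 13).** The tether is an ordinary ester of epoxy alcohol 12 and (S)-acid 14, which brings C5' in enantiopure form from racemic acid 13.

**Epoxide C–O bonds (12 ⇒ 11).** The epoxide comes from the C1=C5 alkene of allylic alcohol 11. A Sharpless asymmetric epoxidation is chosen because it touches only the allylic alcohol alkene and sets the face by reagent control rather than by the remote C3 centre.

**Cβ–Cγ and Cα–CH3 (11 ⇒ 8 + 9, through 10).** The (E)-trisubstituted alkene is cut into terminal alkyne 8, a methyl group and prenyl bromide 9. Syn carbometalation fixes the E geometry; the allylation gives the skipped diene.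

**Functional-group changes (8 ⇐ 7 ⇐ 6 ⇐ 5 ⇐ 4 ⇐ 3).** The alkyne carbon pair comes from the C3 carboxyl (acid 4, alcohol 5, aldehyde 6, alkyne 7), and the C1 hydroxymethyl from the conjugated ethyl ester. The ester is reduced before the carbometalation so that no carbonyl group meets the aluminium reagent. The tert-butyl/ethyl pair in 3 makes the two carboxyls distinguishable.

**C1–C2 and C3–C4 (3 ⇒ 1 + 2).** Diester 3 is cut into ethyl buta-2,3-dienoate 1 and tert-butyl acrylate 2. Both are commercial, so the strategic step opens the synthesis and the only stereocentre it creates, C3, is set by a chiral phosphine catalyst.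

## Alternatives that were turned down

**Alternative 1:** Ring A is taken from (R)-limonene A1 by ring contraction, and the C5–C1' bond is made by the same enolate–epoxide lactonisation that gives hydroxy δ-lactone A2 (identical with 17).
- For it: C3 is bought enantiopure, with no dependence on a catalytic asymmetric step. Its key step sets C5 by inversion and frees the C1 hydroxyl in one operation; the chosen route uses the same event as step 11.
- Against it: the carbon pattern of A1 does not fit. Oxidative cleavage and aldol ring contraction leave a two-carbon acetyl group on C1, so one carbon has to be excised. The isopropenyl group on C3 must then be turned into an (E)-trisubstituted alkene, for which cross-metathesis of a 1,1-disubstituted alkene gives poor geometric control. The ring alkene must also be cleaved in the presence of the isopropenyl group.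
- Comparison: Alternative 1 is stronger on the security of the absolute configuration at C3 and on cost. The chosen route offers the exact carbon count at C1 and C3, two distinguishable carboxyls, and an alkyne from which the E geometry follows by syn addition.

**Alternative 2:** Ring A is closed at C1–C5: keto enoate A3 is reduced by SmI2 to a ketyl that adds 5-exo-trig to the enoate β-carbon, and protonation of the samarium enolate gives hydroxy ester A4.
- For it: one step makes the ring, the quaternary carbinol C1 and C5. The chelated transition state should place the hydroxyl and the acetate arm trans, which is the relation needed. On the C1–O bond it is more direct than the chosen route, which needs an epoxidation and an opening.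
- Against it: C3 has to be set beforehand in an open chain and influences the new centres only through a 1,3-relationship. Ring B is still missing, and building it from the acetate arm means creating C1' and C5' under acyclic control next to an enolisable position. SmI2 is needed in excess of two equivalents, and the side chain is again only an isopropenyl group.
- Comparison: the chosen route forms C5–C1' with C5' already in place and C1' inside a ring, by a stereospecific inversion.

**Alternative 3:** Ring B is closed last at C4'–C5' by a silicon-directed Nazarov cyclisation of β-silyl dienone A5 with FeCl3, giving A6 after loss of the silyl group (C3'=C4') and protonation at C1'.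
- For it: it is convergent, the alkene position in ring B is unambiguous, and the iodoalkene in A6 allows the oxygenated side chain to be attached by cross-coupling. On the last point it is stronger than the chosen route, whose final ene reaction is only moderately selective.
- Against it: the sense of conrotation, which sets C5', is steered only by the distant ring-A centres. C1' comes from a kinetic protonation that must give the less stable cis isomer. A strong Lewis acid meets a tertiary silyl ether, an iodoalkene and an acetate. A5 itself still requires the C5–C1' bond to be made with control at C5.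
- Comparison: the chosen route brings C5' from a resolved acid and sets C5 and C1' in a cyclic, stereospecific step.

Key step: step 1

Assumption 1: the sense of induction of the bicyclic phosphine in step 1 is not predictable from a simple model; the antipode that gives (4S)-3 is chosen after a test run.
Assumption 2: step 9 is written for the 1-phenylethylamine antipode whose less soluble salt carries the (S)-acid.

## Route

Step 1
Reactants: 1 ethyl buta-2,3-dienoate; 2 tert-butyl acrylate
Product: 3 4-tert-butyl 1-ethyl (4S)-cyclopent-1-ene-1,4-dicarboxylate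
Conditions: enantiopure 2,5-diisopropyl-7-phenyl-7-phosphabicyclo[2.2.1]heptane (10 mol %), toluene, 0 °C, slow addition of 1
Reagents that add atoms: none
Why: The phosphine adds to the central carbon of 1 to give a zwitterionic 1,3-dipole; its α-carbon adds to the terminus of 2 (bond C1–C2), the new ester enolate closes on the γ-carbon of the vinylphosphonium unit (bond C3–C4), and a proton shift followed by loss of the phosphine leaves the C1=C5 alkene conjugated to the ethyl ester. The closest known reaction is the phosphine-catalysed allenoate–alkene (3+2) annulation (Lu annulation), which has enantioselective versions with acrylates and rigid P-chiral phosphines. Ring A closes in the second bond-forming event, stepwise; formally this is a 5-endo-trig addition of the enolate to the vinylphosphonium, better seen as the second stage of an asynchronous dipolar annulation. The one new stereocentre, C3 (the acrylate α-carbon), is fixed in this ring closure and is controlled only by the chiral phosphine bound in the dipole. The step needs α- over γ-regiochemistry and enantiofacial control; the bulky tert-butyl ester and the rigid bicyclic phosphine should favour the α-adduct, in which the two esters are 1,3 across C2. The alkene position is fixed by the mechanism, and the two esters are chemically distinct for what follows.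

Step 2
Reactants: 3 4-tert-butyl 1-ethyl (4S)-cyclopent-1-ene-1,4-dicarboxylate
Product: 4 (1S)-3-(ethoxycarbonyl)cyclopent-3-ene-1-carboxylic acid
Conditions: CF3CO2H, CH2Cl2, 0 °C to rt
Reagents that add atoms: none
Why: Acidolysis of the tert-butyl ester through the tert-butyl cation leaves the ethyl ester and the conjugated alkene alone, and C3 is not enolised under acid. The acid can be crystallised as a salt with a chiral amine to raise the ee if needed.

Step 3
Reactants: 4 (1S)-3-(ethoxycarbonyl)cyclopent-3-ene-1-carboxylic acid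
Product: 5 ethyl (4S)-4-(hydroxymethyl)cyclopent-1-ene-1-carboxylate
Conditions: BH3·SMe2, THF, -10 to 0 °C
Reagents that add atoms: none
Why: Borane reduces a free carboxylic acid through its acyloxyborane much faster than an ester, and the ester-deactivated trisubstituted alkene is hydroborated only slowly at this temperature.

Step 4
Reactants: 5 ethyl (4S)-4-(hydroxymethyl)cyclopent-1-ene-1-carboxylate
Product: 6 ethyl (4S)-4-formylcyclopent-1-ene-1-carboxylate
Conditions: Dess–Martin periodinane, NaHCO3, CH2Cl2, 0 °C to rt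
Reagents that add atoms: none
Why: Dess–Martin oxidation under buffered, near-neutral conditions stops at the aldehyde and should not epimerise the α-carbon (C3).

Step 5
Reactants: 6 ethyl (4S)-4-formylcyclopent-1-ene-1-carboxylate
Product: 7 ethyl (4S)-4-ethynylcyclopent-1-ene-1-carboxylate
Conditions: dimethyl (1-diazo-2-oxopropyl)phosphonate, K2CO3, EtOH, 0 °C
Reagents that add atoms: dimethyl (1-diazo-2-oxopropyl)phosphonate, COP(=O)(OC)C(=[N+]=[N-])C(C)=O
Why: Ohira–Bestmann homologation: ethoxide removes the acetyl group, the diazomethylphosphonate anion adds to the aldehyde, and the alkylidene carbene rearranges to the terminal alkyne. Ethanol keeps the ethyl ester unchanged, and low temperature with short contact time limits enolisation of the α-stereogenic aldehyde.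

Step 6
Reactants: 7 ethyl (4S)-4-ethynylcyclopent-1-ene-1-carboxylate
Product: 8 [(4S)-4-ethynylcyclopent-1-en-1-yl]methanol
Conditions: iBu2AlH (2.5 equiv), CH2Cl2, -78 °C; aq. potassium sodium tartrate (KNaC4H4O6)
Reagents that add atoms: none
Why: 1,2-Reduction of the conjugated ester gives the allylic alcohol; the terminal alkyne is inert to iBu2AlH at this temperature. Doing this before the carbometalation keeps the carbonyl group away from Me3Al and Cp2ZrCl2.

Step 7
Reactants: 8 [(4S)-4-ethynylcyclopent-1-en-1-yl]methanol; 9 prenyl bromide (1-bromo-3-methylbut-2-ene)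
Product: 11 [(4S)-4-[(2E)-6-methylhepta-2,5-dien-2-yl]cyclopent-1-en-1-yl]methanol, via alkenyldimethylalane 10 (not isolated)
Conditions: Me3Al (3 equiv), Cp2ZrCl2 (0.3 equiv), CH2Cl2, 0 °C to rt; volatiles removed; then 9, Pd(PPh3)4 (5 mol %), THF, 0 °C to rt
Reagents that add atoms: trimethylaluminium, C[Al](C)C
Why: Negishi carboalumination adds methyl and aluminium syn across the terminal alkyne with aluminium at the terminus (the hydroxyl is carried as its aluminium alkoxide), so alane 10 is (E). Palladium-catalysed allylation of the alkenylalane then joins the primary terminus of the prenyl unit with retention, giving the (E)-Cα=Cβ alkene and the skipped diene.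

Step 8
Reactants: 11 [(4S)-4-[(2E)-6-methylhepta-2,5-dien-2-yl]cyclopent-1-en-1-yl]methanol
Product: 12 [(1S,3S,5S)-3-[(2E)-6-methylhepta-2,5-dien-2-yl]-6-oxabicyclo[3.1.0]hexan-1-yl]methanol
Conditions: Ti(OiPr)4 (10 mol %), L-(+)-diethyl tartrate (12 mol %), tBuOOH, 4 Å molecular sieves, CH2Cl2, -20 °C
Reagents that add atoms: tert-butyl hydroperoxide, CC(C)(C)OO
Why: Sharpless asymmetric epoxidation oxidises only the allylic alcohol alkene, so the two side-chain alkenes stay. With the L-(+)-tartrate the carbinol-bearing carbon C1 should become (S), which puts the epoxide oxygen on the face anti to the C3 substituent, the face the substrate should also prefer; this sets the C1–O bond and prepares C5 for inversion.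

Step 9
Reactants: 13 racemic 3-methylpent-4-enoic acid
Product: 14 (3S)-3-methylpent-4-enoic acid
Conditions: 1-phenylethylamine (1 equiv, the enantiomer that delivers (3S)-14), acetone/EtOAc, fractional crystallisation of the less soluble salt; then 1 M HCl, Et2O
Reagents that add atoms: none
Why: Classical resolution through diastereomeric ammonium carboxylates; the liberated acid supplies C5' in enantiopure form.

Step 10
Reactants: 12 [(1S,3S,5S)-3-[(2E)-6-methylhepta-2,5-dien-2-yl]-6-oxabicyclo[3.1.0]hexan-1-yl]methanol; 14 (3S)-3-methylpent-4-enoic acid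
Product: 15 [(1S,3S,5S)-3-[(2E)-6-methylhepta-2,5-dien-2-yl]-6-oxabicyclo[3.1.0]hexan-1-yl]methyl (3S)-3-methylpent-4-enoate
Conditions: EDC·HCl, DMAP (cat.), CH2Cl2, 0 °C to rt
Reagents that add atoms: none
Why: Steglich esterification of the primary alcohol under neutral conditions leaves the epoxide and all stereocentres untouched.

Step 11
Reactants: 15 [(1S,3S,5S)-3-[(2E)-6-methylhepta-2,5-dien-2-yl]-6-oxabicyclo[3.1.0]hexan-1-yl]methyl (3S)-3-methylpent-4-enoate
Product: 17 (4S,4aS,6S,7aR)-4-[(2R)-but-3-en-2-yl]-7a-hydroxy-6-[(2E)-6-methylhepta-2,5-dien-2-yl]hexahydrocyclopenta[c]pyran-3(1H)-one (cis-fused hydroxy δ-lactone), via lithium ester enolate 16 (not isolated)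
Conditions: LiN(SiMe3)2 (1.3 equiv), THF, -78 to 0 °C; AcOH; then DBU (0.3 equiv), CH2Cl2, rt
Reagents that add atoms: none
Why: Enolate–epoxide cyclisation of the Stork epoxynitrile type: enolate 16 attacks C5 from the face opposite the epoxide oxygen (SN2, inversion) in a 6-(enolendo)-exo-tet closure, while attack at the fully substituted C1 is blocked, so the cis-fused δ-lactone and the C1 tertiary alcohol result. C5 is set by inversion of the Sharpless epoxide; the C1' substituent should occupy the convex face, trans to C4, and DBU equilibration of the enolisable lactone converges any C1' epimer to that isomer.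

Step 12
Reactants: 17 the cis-fused hydroxy δ-lactone
Product: 18 (2S,3R)-2-[(1S,2R,4S)-2-hydroxy-2-(hydroxymethyl)-4-[(2E)-6-methylhepta-2,5-dien-2-yl]cyclopentyl]-N-methoxy-N,3-dimethylpent-4-enamide
Conditions: MeNH(OMe)·HCl (3 equiv), Me3Al (3 equiv), CH2Cl2, 0 °C to rt; used crude
Reagents that add atoms: N,O-dimethylhydroxylamine hydrochloride, CNOC.Cl
Why: Weinreb aminolysis of a lactone with the aluminium amide opens the ring at the acyl carbon without base strong enough to enolise C1'. The hydroxy amide is used at once to avoid re-lactonisation.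

Step 13
Reactants: 18 the Weinreb amide diol
Product: 19 (4S,5R)-4-[(1S,2R,4S)-2-hydroxy-2-(hydroxymethyl)-4-[(2E)-6-methylhepta-2,5-dien-2-yl]cyclopentyl]-5-methylhepta-1,6-dien-3-one
Conditions: CH2=CHMgBr (5 equiv), THF, -78 to -20 °C, amide added to the Grignard reagent; inverse quench into cold aq. KHSO4
Reagents that add atoms: vinylmagnesium bromide, C=C[Mg]Br
Why: Grignard addition to a Weinreb amide stops at the chelated tetrahedral intermediate and gives the vinyl ketone only on work-up; two extra equivalents cover the hydroxyls. The acidic inverse quench protonates the released hydroxylamine before it can add to the enone, and the low temperature protects C1'.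

Step 14
Reactants: 19 the vinyl ketone diol
Product: 20 (4R,5S)-5-[(1S,2R,4S)-2-hydroxy-2-(hydroxymethyl)-4-[(2E)-6-methylhepta-2,5-dien-2-yl]cyclopentyl]-4-methylcyclopent-2-en-1-one
Conditions: second-generation Grubbs catalyst RuCl2(=CHPh)(H2IMes)(PCy3) (5 mol %), CH2Cl2 (5 mM), 40 °C
Reagents that add atoms: none
Why: Ring-closing metathesis between the two monosubstituted alkenes closes the five-membered enone (C3'=C4') with loss of ethene. The trisubstituted side-chain alkenes react far more slowly, and no stereocentre is touched.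

Step 15
Reactants: 20 the cyclopentenone diol
Product: 21 [(1R,2S,4S)-1-hydroxy-4-[(2E)-6-methylhepta-2,5-dien-2-yl]-2-[(1S,5R)-5-methyl-2-oxocyclopent-3-en-1-yl]cyclopentyl]methyl acetate
Conditions: Ac2O (1.5 equiv), pyridine, CH2Cl2, 0 °C to rt
Reagents that add atoms: acetic anhydride, CC(=O)OC(C)=O
Why: Acylation takes the primary hydroxyl and leaves the hindered tertiary one; pyridine is too weak a base to enolise C1'.

Step 16
Reactants: 21 the skipped-diene acetate
Product: 22 [(1R,2S,4S)-1-hydroxy-4-[(2E,4E)-6-hydroperoxy-6-methylhepta-2,4-dien-2-yl]-2-[(1S,5R)-5-methyl-2-oxocyclopent-3-en-1-yl]cyclopentyl]methyl acetate (target)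
Conditions: O2, visible light, tetraphenylporphyrin (cat.), CH2Cl2, -20 °C, stopped at partial conversion; no reductive work-up
Reagents that add atoms: dioxygen (as singlet oxygen), O=O
Why: Schenck ene reaction: singlet oxygen adds to the terminal trisubstituted alkene, takes a doubly allylic hydrogen from Cγ on the more substituted side, and places the hydroperoxide on Cε with a new (E)-Cγ=Cδ alkene in conjugation. The enone is inert to this electrophilic oxidant; regioisomeric hydroperoxides are expected as by-products and are separated by chromatography.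

## Compound list

1 | ethyl buta-2,3-dienoate | C=C=CC(=O)OCC | starting material
2 | tert-butyl acrylate | C=CC(=O)OC(C)(C)C | starting material
3 | 4-tert-butyl 1-ethyl (4S)-cyclopent-1-ene-1,4-dicarboxylate | CCOC(=O)C1=CC[C@H](C(=O)OC(C)(C)C)C1 | intermediate
4 | (1S)-3-(ethoxycarbonyl)cyclopent-3-ene-1-carboxylic acid | CCOC(=O)C1=CC[C@H](C(=O)O)C1 | intermediate
5 | ethyl (4S)-4-(hydroxymethyl)cyclopent-1-ene-1-carboxylate | CCOC(=O)C1=CC[C@H](CO)C1 | intermediate
6 | ethyl (4S)-4-formylcyclopent-1-ene-1-carboxylate | CCOC(=O)C1=CC[C@H](C=O)C1 | intermediate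
7 | ethyl (4S)-4-ethynylcyclopent-1-ene-1-carboxylate | CCOC(=O)C1=CC[C@H](C#C)C1 | intermediate
8 | [(4S)-4-ethynylcyclopent-1-en-1-yl]methanol | OCC1=CC[C@H](C#C)C1 | intermediate
9 | prenyl bromide (1-bromo-3-methylbut-2-ene) | CC(C)=CCBr | starting material
10 | (E)-alkenyldimethylalane from 8: the 1-(dimethylalumanyl)prop-1-en-2-yl compound, hydroxyl as O–AlMe2 | C[Al](C)OCC1=CC[C@H](/C(C)=C/[Al](C)C)C1 | intermediate (not isolated)
11 | [(4S)-4-[(2E)-6-methylhepta-2,5-dien-2-yl]cyclopent-1-en-1-yl]methanol | OCC1=CC[C@H](/C(C)=C/CC=C(C)C)C1 | intermediate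
12 | [(1S,3S,5S)-3-[(2E)-6-methylhepta-2,5-dien-2-yl]-6-oxabicyclo[3.1.0]hexan-1-yl]methanol | OC[C@@]1(O2)C[C@@H](/C(C)=C/CC=C(C)C)C[C@@H]12 | intermediate
13 | racemic 3-methylpent-4-enoic acid | C=CC(C)CC(=O)O | starting material
14 | (3S)-3-methylpent-4-enoic acid | C=C[C@H](CC(=O)O)C | intermediate
15 | [(1S,3S,5S)-3-[(2E)-6-methylhepta-2,5-dien-2-yl]-6-oxabicyclo[3.1.0]hexan-1-yl]methyl (3S)-3-methylpent-4-enoate | C=C[C@H](CC(=O)OC[C@@]1(O2)C[C@@H](/C(C)=C/CC=C(C)C)C[C@@H]12)C | intermediate
16 | lithium enolate of ester 15 | [Li+].[O-]C(=C[C@H](C)C=C)OC[C@@]1(O2)C[C@@H](/C(C)=C/CC=C(C)C)C[C@@H]12 | intermediate (not isolated)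
17 | (4S,4aS,6S,7aR)-4-[(2R)-but-3-en-2-yl]-7a-hydroxy-6-[(2E)-6-methylhepta-2,5-dien-2-yl]hexahydrocyclopenta[c]pyran-3(1H)-one | O=C1OC[C@@]2(O)C[C@@H](/C(C)=C/CC=C(C)C)C[C@H]2[C@@H]1[C@H](C)C=C | intermediate
18 | (2S,3R)-2-[(1S,2R,4S)-2-hydroxy-2-(hydroxymethyl)-4-[(2E)-6-methylhepta-2,5-dien-2-yl]cyclopentyl]-N-methoxy-N,3-dimethylpent-4-enamide | OC[C@@]1(O)C[C@@H](/C(C)=C/CC=C(C)C)C[C@H]1[C@@H](C(=O)N(C)OC)[C@H](C)C=C | intermediate
19 | (4S,5R)-4-[(1S,2R,4S)-2-hydroxy-2-(hydroxymethyl)-4-[(2E)-6-methylhepta-2,5-dien-2-yl]cyclopentyl]-5-methylhepta-1,6-dien-3-one | OC[C@@]1(O)C[C@@H](/C(C)=C/CC=C(C)C)C[C@H]1[C@@H](C(=O)C=C)[C@H](C)C=C | intermediate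
20 | (4R,5S)-5-[(1S,2R,4S)-2-hydroxy-2-(hydroxymethyl)-4-[(2E)-6-methylhepta-2,5-dien-2-yl]cyclopentyl]-4-methylcyclopent-2-en-1-one | OC[C@@]1(O)C[C@@H](/C(C)=C/CC=C(C)C)C[C@H]1[C@H]1C(=O)C=C[C@H]1C | intermediate
21 | [(1R,2S,4S)-1-hydroxy-4-[(2E)-6-methylhepta-2,5-dien-2-yl]-2-[(1S,5R)-5-methyl-2-oxocyclopent-3-en-1-yl]cyclopentyl]methyl acetate | CC(=O)OC[C@@]1(O)C[C@@H](/C(C)=C/CC=C(C)C)C[C@H]1[C@H]1C(=O)C=C[C@H]1C | intermediate
22 | [(1R,2S,4S)-1-hydroxy-4-[(2E,4E)-6-hydroperoxy-6-methylhepta-2,4-dien-2-yl]-2-[(1S,5R)-5-methyl-2-oxocyclopent-3-en-1-yl]cyclopentyl]methyl acetate | CC(=O)OC[C@@]1(O)C[C@@H](/C(C)=C/C=C/C(C)(C)OO)C[C@H]1[C@H]1C(=O)C=C[C@H]1C | target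

## Step count and least certain steps

Total step count: 16. Longest linear sequence: 15 steps (steps 1–8 and 10–16); step 9 is a one-step side branch.

**Step 1 (key step).** Regiocontrol may erode through bonding at the γ-carbon of the dipole, and enantiofacial control may be incomplete because the small acrylate has no second binding point to the catalyst; oligomerisation of 1 by the nucleophilic phosphine competes if its concentration is high. Fallback: 1 and 2 are combined with triphenylphosphine to give racemic 4-tert-butyl 1-ethyl cyclopent-1-ene-1,4-dicarboxylate F1, freed of the γ-isomer by chromatography. CF3CO2H cleavage gives racemic 3-(ethoxycarbonyl)cyclopent-3-ene-1-carboxylic acid F2, which is resolved as a 1-phenylethylammonium salt. The route is rejoined at 4.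

**Step 11.** The C–C bond formation may be slow, because lithium ester enolates are weak nucleophiles towards epoxides and the backside trajectory at C5 is reached from one conformation only. Base-induced isomerisation of the epoxide to an allylic alcohol and intermolecular ester condensation can then take over, and C1' may form as a mixture. Fallback, from 12: silylation (tBuMe2SiCl, imidazole) gives tert-butyldimethyl{[(1S,3S,5S)-3-[(2E)-6-methylhepta-2,5-dien-2-yl]-6-oxabicyclo[3.1.0]hexan-1-yl]methoxy}silane F3. The dianion of 14 (LiN(iPr)2, 2.2 equiv, THF, warmed) opens F3 at C5 in an intermolecular SN2 reaction to give the silyloxy hydroxy acid (3R)-2-[(1S,2R,4S)-2-({[tert-butyl(dimethyl)silyl]oxy}methyl)-2-hydroxy-4-[(2E)-6-methylhepta-2,5-dien-2-yl]cyclopentyl]-3-methylpent-4-enoic acid F4 as C1' epimers. Bu4NF gives the dihydroxy acid (3R)-2-[(1S,2R,4S)-2-hydroxy-2-(hydroxymethyl)-4-[(2E)-6-methylhepta-2,5-dien-2-yl]cyclopentyl]-3-methylpent-4-enoic acid F5, which is lactonised (EDC, DMAP) and equilibrated with DBU. The route is rejoined at 17.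

**Step 16.** Site and regiochemical control are the weak points: oxygen can add at either trisubstituted alkene and hydrogen can be taken from a methyl group instead of Cγ, and the product diene can take up a second oxygen in a [4+2] addition. Fallback, from 8, with the oxygen at Cε installed before the end. Alane 10 is coupled (Pd(PPh3)4, ZnCl2, THF) with (E)-4-iodo-2-methylbut-3-en-2-ol, pre-mixed with one equivalent of Me3Al, to give (3E,5E)-6-[(1S)-3-(hydroxymethyl)cyclopent-3-en-1-yl]-2-methylhepta-3,5-dien-2-ol F6. Steps 8 and 10–15 are then applied unchanged and give in turn: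
- epoxide [(1S,3S,5S)-3-[(2E,4E)-6-hydroxy-6-methylhepta-2,4-dien-2-yl]-6-oxabicyclo[3.1.0]hexan-1-yl]methanol F7;
- its (3S)-3-methylpent-4-enoate F8;
- lactone (4S,4aS,6S,7aR)-4-[(2R)-but-3-en-2-yl]-7a-hydroxy-6-[(2E,4E)-6-hydroxy-6-methylhepta-2,4-dien-2-yl]hexahydrocyclopenta[c]pyran-3(1H)-one F9;
- Weinreb amide (2S,3R)-2-[(1S,2R,4S)-2-hydroxy-4-[(2E,4E)-6-hydroxy-6-methylhepta-2,4-dien-2-yl]-2-(hydroxymethyl)cyclopentyl]-N-methoxy-N,3-dimethylpent-4-enamide F10;
- vinyl ketone (4S,5R)-4-[(1S,2R,4S)-2-hydroxy-4-[(2E,4E)-6-hydroxy-6-methylhepta-2,4-dien-2-yl]-2-(hydroxymethyl)cyclopentyl]-5-methylhepta-1,6-dien-3-one F11;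
- cyclopentenone (4R,5S)-5-[(1S,2R,4S)-2-hydroxy-4-[(2E,4E)-6-hydroxy-6-methylhepta-2,4-dien-2-yl]-2-(hydroxymethyl)cyclopentyl]-4-methylcyclopent-2-en-1-one F12;
- acetate [(1R,2S,4S)-1-hydroxy-4-[(2E,4E)-6-hydroxy-6-methylhepta-2,4-dien-2-yl]-2-[(1S,5R)-5-methyl-2-oxocyclopent-3-en-1-yl]cyclopentyl]methyl acetate F13.

Acid-catalysed exchange of the doubly allylic tertiary hydroxyl of F13 with concentrated H2O2 (cat. H2SO4, Et2O, 0 °C) should give the hydroperoxide. This last exchange is itself uncertain, since the dienyl cation can be captured at more than one position. The route is rejoined at 22.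

**Step 13.** The hydroxy amide may close back to the lactone before the Grignard reagent adds, which opens the way to double addition. The released hydroxylamine or excess Grignard reagent may add to the new enone, and enolisation at C1' would erode its configuration. Fallback, from 17: iBu2AlH (CH2Cl2, -78 °C) gives lactol (4S,4aS,6S,7aR)-4-[(2R)-but-3-en-2-yl]-6-[(2E)-6-methylhepta-2,5-dien-2-yl]hexahydrocyclopenta[c]pyran-3,7a(1H)-diol F14. CH2=CHMgBr opens it to triol (4S,5R)-4-[(1S,2R,4S)-2-hydroxy-2-(hydroxymethyl)-4-[(2E)-6-methylhepta-2,5-dien-2-yl]cyclopentyl]-5-methylhepta-1,6-dien-3-ol F15 (carbinol epimers). Ring-closing metathesis with the second-generation Grubbs catalyst gives cyclopentenol (4R,5S)-5-[(1S,2R,4S)-2-hydroxy-2-(hydroxymethyl)-4-[(2E)-6-methylhepta-2,5-dien-2-yl]cyclopentyl]-4-methylcyclopent-2-en-1-ol F16, and MnO2 oxidises only the allylic alcohol. The route is rejoined at 20; C1' is never α to a carbonyl group before that point.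

**Step 9.** Enrichment may stall because the salts of a small, flexible β-branched acid may differ too little in solubility. Fallback, which replaces 13 as the source of 14: (4R)-4-phenyl-1,3-oxazolidin-2-one is acylated with (E)-but-2-enoyl chloride to give (4R)-3-[(2E)-but-2-enoyl]-4-phenyl-1,3-oxazolidin-2-one F17. Copper-mediated conjugate addition (CH2=CHMgBr, CuBr·SMe2, THF, -78 °C) to the chelated s-cis imide, anti to the phenyl group, gives (4R)-3-[(3S)-3-methylpent-4-enoyl]-4-phenyl-1,3-oxazolidin-2-one F18, and LiOH/H2O2 releases the acid. The route is rejoined at 14.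

## Further compounds

F1 | step 1 | racemic 4-tert-butyl 1-ethyl cyclopent-1-ene-1,4-dicarboxylate | CCOC(=O)C1=CCC(C(=O)OC(C)(C)C)C1
F2 | step 1 | racemic 3-(ethoxycarbonyl)cyclopent-3-ene-1-carboxylic acid | CCOC(=O)C1=CCC(C(=O)O)C1
F3 | step 11 | tert-butyldimethyl{[(1S,3S,5S)-3-[(2E)-6-methylhepta-2,5-dien-2-yl]-6-oxabicyclo[3.1.0]hexan-1-yl]methoxy}silane | CC(C)(C)[Si](C)(C)OC[C@@]1(O2)C[C@@H](/C(C)=C/CC=C(C)C)C[C@@H]12
F4 | step 11 | (3R)-2-[(1S,2R,4S)-2-({[tert-butyl(dimethyl)silyl]oxy}methyl)-2-hydroxy-4-[(2E)-6-methylhepta-2,5-dien-2-yl]cyclopentyl]-3-methylpent-4-enoic acid (C2 epimers) | CC(C)(C)[Si](C)(C)OC[C@@]1(O)C[C@@H](/C(C)=C/CC=C(C)C)C[C@H]1C(C(=O)O)[C@H](C)C=C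
F5 | step 11 | (3R)-2-[(1S,2R,4S)-2-hydroxy-2-(hydroxymethyl)-4-[(2E)-6-methylhepta-2,5-dien-2-yl]cyclopentyl]-3-methylpent-4-enoic acid (C2 epimers) | OC[C@@]1(O)C[C@@H](/C(C)=C/CC=C(C)C)C[C@H]1C(C(=O)O)[C@H](C)C=C
F6 | step 16 | (3E,5E)-6-[(1S)-3-(hydroxymethyl)cyclopent-3-en-1-yl]-2-methylhepta-3,5-dien-2-ol | OCC1=CC[C@H](/C(C)=C/C=C/C(C)(C)O)C1
F7 | step 16 | [(1S,3S,5S)-3-[(2E,4E)-6-hydroxy-6-methylhepta-2,4-dien-2-yl]-6-oxabicyclo[3.1.0]hexan-1-yl]methanol | OC[C@@]1(O2)C[C@@H](/C(C)=C/C=C/C(C)(C)O)C[C@@H]12
F8 | step 16 | [(1S,3S,5S)-3-[(2E,4E)-6-hydroxy-6-methylhepta-2,4-dien-2-yl]-6-oxabicyclo[3.1.0]hexan-1-yl]methyl (3S)-3-methylpent-4-enoate | C=C[C@H](CC(=O)OC[C@@]1(O2)C[C@@H](/C(C)=C/C=C/C(C)(C)O)C[C@@H]12)C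
F9 | step 16 | (4S,4aS,6S,7aR)-4-[(2R)-but-3-en-2-yl]-7a-hydroxy-6-[(2E,4E)-6-hydroxy-6-methylhepta-2,4-dien-2-yl]hexahydrocyclopenta[c]pyran-3(1H)-one | O=C1OC[C@@]2(O)C[C@@H](/C(C)=C/C=C/C(C)(C)O)C[C@H]2[C@@H]1[C@H](C)C=C
F10 | step 16 | (2S,3R)-2-[(1S,2R,4S)-2-hydroxy-4-[(2E,4E)-6-hydroxy-6-methylhepta-2,4-dien-2-yl]-2-(hydroxymethyl)cyclopentyl]-N-methoxy-N,3-dimethylpent-4-enamide | OC[C@@]1(O)C[C@@H](/C(C)=C/C=C/C(C)(C)O)C[C@H]1[C@@H](C(=O)N(C)OC)[C@H](C)C=C
F11 | step 16 | (4S,5R)-4-[(1S,2R,4S)-2-hydroxy-4-[(2E,4E)-6-hydroxy-6-methylhepta-2,4-dien-2-yl]-2-(hydroxymethyl)cyclopentyl]-5-methylhepta-1,6-dien-3-one | OC[C@@]1(O)C[C@@H](/C(C)=C/C=C/C(C)(C)O)C[C@H]1[C@@H](C(=O)C=C)[C@H](C)C=C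
F12 | step 16 | (4R,5S)-5-[(1S,2R,4S)-2-hydroxy-4-[(2E,4E)-6-hydroxy-6-methylhepta-2,4-dien-2-yl]-2-(hydroxymethyl)cyclopentyl]-4-methylcyclopent-2-en-1-one | OC[C@@]1(O)C[C@@H](/C(C)=C/C=C/C(C)(C)O)C[C@H]1[C@H]1C(=O)C=C[C@H]1C
F13 | step 16 | [(1R,2S,4S)-1-hydroxy-4-[(2E,4E)-6-hydroxy-6-methylhepta-2,4-dien-2-yl]-2-[(1S,5R)-5-methyl-2-oxocyclopent-3-en-1-yl]cyclopentyl]methyl acetate | CC(=O)OC[C@@]1(O)C[C@@H](/C(C)=C/C=C/C(C)(C)O)C[C@H]1[C@H]1C(=O)C=C[C@H]1C
F14 | step 13 | (4S,4aS,6S,7aR)-4-[(2R)-but-3-en-2-yl]-6-[(2E)-6-methylhepta-2,5-dien-2-yl]hexahydrocyclopenta[c]pyran-3,7a(1H)-diol (anomers) | OC1OC[C@@]2(O)C[C@@H](/C(C)=C/CC=C(C)C)C[C@H]2[C@@H]1[C@H](C)C=C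
F15 | step 13 | (4S,5R)-4-[(1S,2R,4S)-2-hydroxy-2-(hydroxymethyl)-4-[(2E)-6-methylhepta-2,5-dien-2-yl]cyclopentyl]-5-methylhepta-1,6-dien-3-ol (C3 epimers) | OC[C@@]1(O)C[C@@H](/C(C)=C/CC=C(C)C)C[C@H]1[C@@H](C(O)C=C)[C@H](C)C=C
F16 | step 13 | (4R,5S)-5-[(1S,2R,4S)-2-hydroxy-2-(hydroxymethyl)-4-[(2E)-6-methylhepta-2,5-dien-2-yl]cyclopentyl]-4-methylcyclopent-2-en-1-ol (C1 epimers) | OC[C@@]1(O)C[C@@H](/C(C)=C/CC=C(C)C)C[C@H]1[C@H]1C(O)C=C[C@H]1C
F17 | step 9 | (4R)-3-[(2E)-but-2-enoyl]-4-phenyl-1,3-oxazolidin-2-one | C/C=C/C(=O)N1[C@H](c2ccccc2)COC1=O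
F18 | step 9 | (4R)-3-[(3S)-3-methylpent-4-enoyl]-4-phenyl-1,3-oxazolidin-2-one | C=C[C@H](CC(=O)N1[C@H](c2ccccc2)COC1=O)C
A1 | alternative 1 | (R)-limonene, (4R)-1-methyl-4-(prop-1-en-2-yl)cyclohex-1-ene | CC1=CC[C@@H](CC1)C(C)=C
A2 | alternative 1 | (4S,4aS,6S,7aR)-4-[(2R)-but-3-en-2-yl]-7a-hydroxy-6-[(2E)-6-methylhepta-2,5-dien-2-yl]hexahydrocyclopenta[c]pyran-3(1H)-one (same compound as 17) | O=C1OC[C@@]2(O)C[C@@H](/C(C)=C/CC=C(C)C)C[C@H]2[C@@H]1[C@H](C)C=C
A3 | alternative 2 | methyl (2E,5S)-8-(methoxymethoxy)-7-oxo-5-(prop-1-en-2-yl)oct-2-enoate | COCOCC(=O)C[C@@H](C(C)=C)C/C=C/C(=O)OC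
A4 | alternative 2 | methyl 2-[(1S,2R,4S)-2-hydroxy-2-[(methoxymethoxy)methyl]-4-(prop-1-en-2-yl)cyclopentyl]acetate | COCOC[C@@]1(O)C[C@@H](C(C)=C)C[C@H]1CC(=O)OC
A5 | alternative 3 | [(1R,2S,4S)-4-[(E)-1-iodoprop-1-en-2-yl]-2-[(2E,5E)-4-oxo-6-(trimethylsilyl)hexa-2,5-dien-3-yl]-1-[(triethylsilyl)oxy]cyclopentyl]methyl acetate | CC(=O)OC[C@@]1(O[Si](CC)(CC)CC)C[C@@H](/C(C)=C/I)C[C@H]1/C(=C\C)C(=O)/C=C/[Si](C)(C)C
A6 | alternative 3 | [(1R,2S,4S)-4-[(E)-1-iodoprop-1-en-2-yl]-2-[(1S,5R)-5-methyl-2-oxocyclopent-3-en-1-yl]-1-[(triethylsilyl)oxy]cyclopentyl]methyl acetate | CC(=O)OC[C@@]1(O[Si](CC)(CC)CC)C[C@@H](/C(C)=C/I)C[C@H]1[C@H]1C(=O)C=C[C@H]1C
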